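**Retrosynthetic overview**

1. Target 34 ← desilylation/bis-angeloylation ← 7,9,15-triol 30 ← two hydroxyl-directed reductions (C15–OH sets C7, C7–OH sets C9) of trione 28 ← Claisen condensation (C7–C8, seven-membered ring) of diketone ester 26.
2. 26 ← Raney nickel desulfurisation and ketal hydrolysis of cage 24 ← crossed intramolecular [2+2] photocycloaddition of thiopyranone 23, forming C4–C10 and C5–C11 and closing the cyclobutane and both six-membered rings of the bicyclo[3.1.1]heptanone in one operation.
3. Enabling feature: the cyclobutane C4–C5–C11–C10 is the adduct of the C10=C11 enone (conjugated to the C1 ketone) and a C4=C5 alkene that hangs from C2 through the single atom C3. Tying C2 to the C10-methyl carbon through a temporary sulfur atom gives a 6-allylcyclohex-2-enone pattern, whose photocycloaddition is crossed, and fixes the 10-methyl group syn to C1.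
4. 23 ← cyclic sulfonium ylide [2,3] shift of diazoketone 21 ← thiol 18 + allylic bromide 17; C3 comes from a CBS reduction through two sigmatropic chirality transfers, C6 from enzymatic desymmetrisation of malonate 5.
5. Ring order: temporary thiopyranone → cyclobutane plus two six-membered rings (step 14) → sulfur ring removed → seven-membered ring (step 16).

Key step: step 14

**Remarks**

- Numbering in names follows longipinane: C1 ketone, C2 (CH2), C3 (CH–CH3), C4, C5, C6 (quaternary, CH3 and C15H2O), C7 (O), C8 (CH2), C9 (O), C10 (quaternary, CH3), C11; the cyclobutane is C4–C5–C11–C10. The target is (3R,4S,5S,6S,7R,9R,10R,11R).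
- Assumption: pig liver esterase is taken to hydrolyse the ester of 5 that leads to (R)-6. If the enzyme gives the antipode, the two carbonyl manipulations (steps 4 and 5) are exchanged so that the same aldehyde 8 results.
- C2 of 23 is epimerisable (alpha to the ketone and to sulfur); the 2R epimer, which is the one that can cyclise, is drawn.
- Step 20 consumes two molecules of angelic acid 32, one for each secondary hydroxyl group; the first is entered as reactant 32 and the second under the reagents that add atoms.

**Route**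

Step 1
Reactants: 1 dimethyl 2-methylpropanedioate; 2 formaldehyde
Product: 3 dimethyl 2-(hydroxymethyl)-2-methylpropanedioate
Conditions: 37% aq. CH2O, KHCO3 (cat.), H2O, 20 °C
Reagents that add atoms: none
Why: Aldol-type hydroxymethylation of the single acidic malonate C–H should stop cleanly at mono-addition.

Step 2
Reactants: 3 dimethyl 2-(hydroxymethyl)-2-methylpropanedioate; 4 2-methylpropene
Product: 5 dimethyl 2-(tert-butoxymethyl)-2-methylpropanedioate
Conditions: isobutene (excess), H2SO4 (cat.), CH2Cl2, sealed vessel, 20 °C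
Reagents that add atoms: none
Why: Acid-catalysed addition of the primary alcohol to isobutene should give the tert-butyl ether, and the quaternary carbon rules out elimination.

Step 3
Reactants: 5 dimethyl 2-(tert-butoxymethyl)-2-methylpropanedioate
Product: 6 (2R)-3-tert-butoxy-2-(methoxycarbonyl)-2-methylpropanoic acid
Conditions: pig liver esterase, phosphate buffer pH 7.5 (pH-stat, 1 M NaOH), 25 °C; then HCl to pH 2
Reagents that add atoms: water, O
Why: Enzymatic desymmetrisation of the prochiral diester should hydrolyse one enantiotopic ester and so set the quaternary centre that becomes C6.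

Step 4
Reactants: 6 (2R)-3-tert-butoxy-2-(methoxycarbonyl)-2-methylpropanoic acid
Product: 7 methyl (2S)-3-tert-butoxy-2-(hydroxymethyl)-2-methylpropanoate
Conditions: BH3·SMe2, THF, 0 → 20 °C; MeOH
Reagents that add atoms: none
Why: Borane reduces the carboxylic acid chemoselectively in the presence of the methyl ester, and the stereocentre is not touched.

Step 5
Reactants: 7 methyl (2S)-3-tert-butoxy-2-(hydroxymethyl)-2-methylpropanoate
Product: 8 methyl (2R)-3-tert-butoxy-2-formyl-2-methylpropanoate
Conditions: Dess–Martin periodinane, CH2Cl2, 0 → 20 °C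
Reagents that add atoms: none
Why: Dess–Martin oxidation should give the non-enolisable aldehyde without risk to the quaternary centre.

Step 6
Reactants: 8 methyl (2R)-3-tert-butoxy-2-formyl-2-methylpropanoate; 9 1-(triphenyl-λ5-phosphanylidene)propan-2-one
Product: 10 methyl (2S,3E)-2-(tert-butoxymethyl)-2-methyl-5-oxohex-3-enoate
Conditions: toluene, 90 °C
Reagents that add atoms: none
Why: Wittig olefination with a stabilised ylide should give the E-enone, and the aldehyde reacts in preference to the hindered ester.

Step 7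
Reactants: 10 methyl (2S,3E)-2-(tert-butoxymethyl)-2-methyl-5-oxohex-3-enoate
Product: 11 methyl (2S,3E,5S)-2-(tert-butoxymethyl)-5-hydroxy-2-methylhex-3-enoate
Conditions: (R)-2-methyl-CBS-oxazaborolidine (10 mol%), catecholborane, toluene, −78 °C
Reagents that add atoms: none
Why: Corey–Bakshi–Shibata 1,2-reduction of the methyl enone is catalyst-controlled (alkenyl as the large group) and should set the 5S carbinol.

Step 8
Reactants: 11 methyl (2S,3E,5S)-2-(tert-butoxymethyl)-5-hydroxy-2-methylhex-3-enoate
Product: 13 methyl (2S,3S,4E)-2-(tert-butoxymethyl)-2-methyl-3-[(methylsulfanyl)carbonylsulfanyl]hex-4-enoate, via O-allyl S-methyl xanthate 12 (not isolated)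
Conditions: NaH, THF, 0 °C; CS2; MeI; then 50 °C
Reagents that add atoms: carbon disulfide, S=C=S; iodomethane, CI
Why: The allylic xanthate should undergo the thione-to-thiol [3,3]-sigmatropic shift (driven by C=S → C=O) through a chair transition state with equatorial methyl, transferring the C5 configuration suprafacially to the new C3–S centre and giving the E-alkene.

Step 9
Reactants: 14 3,3-dimethoxybutan-2-one; 15 dimethyl (2-oxopropyl)phosphonate
Product: 16 (3E)-5,5-dimethoxy-4-methylhex-3-en-2-one
Conditions: NaH, THF, 0 → 65 °C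
Reagents that add atoms: none
Why: Horner–Wadsworth–Emmons olefination of the α,α-dialkoxy-activated ketone should place the acyl group trans to the bulky ketal carbon.

Step 10
Reactants: 16 (3E)-5,5-dimethoxy-4-methylhex-3-en-2-one
Product: 17 (3Z)-4-(bromomethyl)-5,5-dimethoxyhex-3-en-2-one
Conditions: N-bromosuccinimide, AIBN (cat.), PhCF3, 80 °C
Reagents that add atoms: N-bromosuccinimide, O=C1CCC(=O)N1Br
Why: Wohl–Ziegler bromination should occur at the only allylic (gamma) methyl group of the enone.

Step 11
Reactants: 13 methyl (2S,3S,4E)-2-(tert-butoxymethyl)-2-methyl-3-[(methylsulfanyl)carbonylsulfanyl]hex-4-enoate; 17 (3Z)-4-(bromomethyl)-5,5-dimethoxyhex-3-en-2-one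
Product: 19 methyl (2S,3S,4E)-2-(tert-butoxymethyl)-3-{[(2Z)-2-(1,1-dimethoxyethyl)-4-oxopent-2-en-1-yl]sulfanyl}-2-methylhex-4-enoate, via thiol 18 (not isolated)
Conditions: H2NCH2CH2NH2, THF, 0 → 20 °C, N2 purge; then 17, Et3N, 0 °C
Reagents that add atoms: none
Why: Aminolysis of the dithiocarbonate by the diamine (cyclic urea formation) frees the thiol, whose SN2 S-alkylation by the allylic bromide is far faster than conjugate addition to the fully substituted enone β-carbon.

Step 12
Reactants: 19 methyl (2S,3S,4E)-2-(tert-butoxymethyl)-3-{[(2Z)-2-(1,1-dimethoxyethyl)-4-oxopent-2-en-1-yl]sulfanyl}-2-methylhex-4-enoate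
Product: 21 methyl (2S,3S,4E)-2-(tert-butoxymethyl)-3-{[(2Z)-5-diazo-2-(1,1-dimethoxyethyl)-4-oxopent-2-en-1-yl]sulfanyl}-2-methylhex-4-enoate, via trifluoroacetyl diketone 20 (not isolated)
Conditions: LiN(SiMe3)2, THF, −78 °C; CF3CO2CH2CF3; then MsN3, Et3N, H2O (1 equiv), MeCN, 20 °C
Reagents that add atoms: methanesulfonyl azide, CS(=O)(=O)N=[N+]=[N-]
Why: Detrifluoroacetylative (Regitz-type) diazo transfer proceeds through the kinetic α′-enolate of the methyl ketone, so the enone, ester and ketal should survive.

Step 13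
Reactants: 21 methyl (2S,3S,4E)-2-(tert-butoxymethyl)-3-{[(2Z)-5-diazo-2-(1,1-dimethoxyethyl)-4-oxopent-2-en-1-yl]sulfanyl}-2-methylhex-4-enoate
Product: 23 methyl (2S,3E,5S)-2-(tert-butoxymethyl)-5-[(2R)-5-(1,1-dimethoxyethyl)-3-oxo-3,6-dihydro-2H-thiopyran-2-yl]-2-methylhex-3-enoate, via cyclic sulfonium ylide 22 (not isolated)
Conditions: Rh2(OAc)4 (1 mol%), CH2Cl2, slow addition, 20 → 40 °C
Reagents that add atoms: none
Why: The rhodium carbenoid is trapped by sulfur to give a six-membered sulfonium ylide whose [2,3]-sigmatropic shift (Doyle–Kirmse type) moves the allyl group to C2 through an envelope transition state with the quaternary substituent exo, which should give the E-alkene and set C3 (net replacement of the C–O bond of 11 by the C2–C3 bond with retention).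

Step 14
Reactants: 23 methyl (2S,3E,5S)-2-(tert-butoxymethyl)-5-[(2R)-5-(1,1-dimethoxyethyl)-3-oxo-3,6-dihydro-2H-thiopyran-2-yl]-2-methylhex-3-enoate
Product: 24 thia-bridged cage adduct: 6-(1,1-dimethoxyethyl)-4-methyl-2-oxobicyclo[3.1.1]heptane with C3 joined through sulfur to the methylene carbon on C6 and C7 bearing the (2S)-1-tert-butoxy-3-methoxy-2-methyl-3-oxopropan-2-yl group (ring configuration as in 34)
Conditions: hν (366 nm, Pyrex), degassed MeCN (5 mM), 20 °C; recovered 2-epimer re-equilibrated with Et3N and resubmitted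
Reagents that add atoms: none
Why: Excitation of the cyclic enone and intersystem crossing give the triplet, whose β-carbon C10 adds to the internal alkene carbon C4 (6-exo-trig, closing the ring C1–C2–C3–C4–C10–C11), and the resulting 1,4-biradical (α-keto radical at C11, secondary radical at C5) collapses after spin inversion to the cyclobutane C4–C5–C11–C10, which also completes the ring C1–C2–C3–C4–C5–C11. The closest known reaction type is the crossed intramolecular [2+2] photocycloaddition of 6-allylcyclohex-2-enones to tricyclo[3.3.1.0(2,7)]nonan-6-ones, of which 23 is the 5-thia analogue with the same connectivity. The crossed regiochemistry that the step needs is secured by the one-carbon link C3 between ring carbon C2 and the alkene, which lets C4 reach C10 while the alternative five-membered closure C11–C4 would build a strained bridged ring. C10 and C11 are set cis (C1 carbonyl and the S–CH2 group on the same face) by the ring that holds the enone, and C4 follows because the new bonds must form on the ring face that carries the side chain. The absolute sense comes from C3, since only the C2 epimer with the 3-methyl group anti to sulfur (2R as drawn) can fold without a methyl/sulfur eclipsing clash, so the pre-set C3 centre decides which enone face reacts. At C5 the bulky quaternary substituent should take the position anti to the C1–C3 bridge during biradical closure, because the syn position collides with the 3-methyl group.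

Step 15
Reactants: 24 thia-bridged cage adduct
Product: 26 methyl (2S)-2-[6-acetyl-4,6-dimethyl-2-oxobicyclo[3.1.1]heptan-7-yl]-3-tert-butoxy-2-methylpropanoate (ring configuration as in 34), via desulfurised dimethyl ketal 25 (not isolated)
Conditions: Raney nickel (Ni, acetone-deactivated), EtOH, 20 °C; filter; then 1 M HCl, THF, 20 °C
Reagents that add atoms: water, O
Why: Raney nickel hydrogenolysis of both C–S bonds should unveil C2H2 and the 10-methyl group without touching a stereocentre, and dilute acid then hydrolyses the dimethyl ketal to the methyl ketone while the tert-butyl ether and ester survive.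

Step 16
Reactants: 26 methyl (2S)-2-[6-acetyl-4,6-dimethyl-2-oxobicyclo[3.1.1]heptan-7-yl]-3-tert-butoxy-2-methylpropanoate
Product: 27 15-tert-butoxylongipinane-1,7,9-trione (ring configuration as in 34)
Conditions: NaH, MeOH (cat.), THF, 65 °C; then cold 1 M HCl
Reagents that add atoms: none
Why: Intramolecular Claisen condensation of the methyl ketone enolate (C8) with the ester (C7) should close the seven-membered ring because both groups sit anti on C10 and C5, the β-diketonate is the thermodynamic sink, and the trans arrangement of C1 and C9 across C10–C11 blocks other closures.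

Step 17
Reactants: 27 15-tert-butoxylongipinane-1,7,9-trione
Product: 28 15-hydroxylongipinane-1,7,9-trione (ring configuration as in 34)
Conditions: CF3CO2H, CH2Cl2, 0 → 20 °C
Reagents that add atoms: none
Why: Acidolysis of the tert-butyl ether (loss of isobutene) should free the primary alcohol without affecting the ketones.

Step 18
Reactants: 28 15-hydroxylongipinane-1,7,9-trione
Product: 30 7,9,15-trihydroxylongipinan-1-one (configuration as in 34), via 7-hydroxy-9-ketone 29 (not isolated)
Conditions: Me4N[BH(OAc)3], MeCN/AcOH 1:1, −30 → 20 °C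
Reagents that add atoms: none
Why: In two successive Evans–Saksena reductions the alkoxyborohydride on C15–OH delivers hydride to C7=O from the CH2OH face (7-OH trans to C15), then the new 7-OH delivers hydride to C9=O to give the trans-1,3-diol, while the C1 ketone has no hydroxyl within reach and should stay.

Step 19
Reactants: 30 7,9,15-trihydroxylongipinan-1-one
Product: 31 15-(tert-butyldimethylsilyloxy)-7,9-dihydroxylongipinan-1-one (configuration as in 34)
Conditions: t-BuMe2SiCl, imidazole, DMF, 0 °C
Reagents that add atoms: tert-butyl(chloro)dimethylsilane, CC(C)(C)[Si](C)(C)Cl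
Why: The primary hydroxyl should be silylated selectively over the two secondary hydroxyls, each of which is flanked by a quaternary carbon.

Step 20
Reactants: 31 15-(tert-butyldimethylsilyloxy)-7,9-dihydroxylongipinan-1-one; 32 (2Z)-2-methylbut-2-enoic acid (angelic acid)
Product: 33 15-(tert-butyldimethylsilyloxy)-7,9-bis{[(2Z)-2-methylbut-2-enoyl]oxy}longipinan-1-one (configuration as in 34)
Conditions: 32 (6 equiv, two of them consumed), 2,4,6-trichlorobenzoyl chloride (6 equiv), Et3N (12 equiv), toluene, 20 °C; then 31, 80 °C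
Reagents that add atoms: (2Z)-2-methylbut-2-enoic acid (angelic acid, the second equivalent of 32 that is consumed), C/C=C(/C)C(=O)O
Why: Yamaguchi esterification through the mixed anhydride without a nucleophilic catalyst should acylate the 7- and 9-hydroxyl groups, each taking one angeloyl group from its own molecule of mixed anhydride, while avoiding the addition–elimination path that isomerises angelate to tiglate.

Step 21
Reactants: 33 15-(tert-butyldimethylsilyloxy)-7,9-bis{[(2Z)-2-methylbut-2-enoyl]oxy}longipinan-1-one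
Product: 34 (3R,4S,5S,6S,7R,9R,10R,11R)-15-hydroxy-7,9-bis{[(2Z)-2-methylbut-2-enoyl]oxy}longipinan-1-one (target)
Conditions: HF·pyridine, THF/pyridine, 0 → 20 °C
Reagents that add atoms: none
Why: Fluoride desilylation under mildly acidic conditions should free the primary alcohol without the base-induced 1,3-acyl migration from O7 to O15.

**Compound list**

1 | dimethyl 2-methylpropanedioate | COC(=O)C(C)C(=O)OC | starting material
2 | formaldehyde | C=O | starting material
3 | dimethyl 2-(hydroxymethyl)-2-methylpropanedioate | COC(=O)C(C)(CO)C(=O)OC | intermediate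
4 | 2-methylpropene | CC(C)=C | starting material
5 | dimethyl 2-(tert-butoxymethyl)-2-methylpropanedioate | COC(=O)C(C)(COC(C)(C)C)C(=O)OC | intermediate
6 | (2R)-3-tert-butoxy-2-(methoxycarbonyl)-2-methylpropanoic acid | OC(=O)[C@@](C(=O)OC)(C)COC(C)(C)C | intermediate
7 | methyl (2S)-3-tert-butoxy-2-(hydroxymethyl)-2-methylpropanoate | OC[C@@](C(=O)OC)(C)COC(C)(C)C | intermediate
8 | methyl (2R)-3-tert-butoxy-2-formyl-2-methylpropanoate | O=C[C@@](C(=O)OC)(C)COC(C)(C)C | intermediate
9 | 1-(triphenyl-λ5-phosphanylidene)propan-2-one | CC(=O)C=P(c1ccccc1)(c1ccccc1)c1ccccc1 | starting material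
10 | methyl (2S,3E)-2-(tert-butoxymethyl)-2-methyl-5-oxohex-3-enoate | CC(=O)/C=C/[C@@](C(=O)OC)(C)COC(C)(C)C | intermediate
11 | methyl (2S,3E,5S)-2-(tert-butoxymethyl)-5-hydroxy-2-methylhex-3-enoate | C[C@H](O)/C=C/[C@@](C(=O)OC)(C)COC(C)(C)C | intermediate
12 | O-allyl S-methyl xanthate of 11 | C[C@H](OC(=S)SC)/C=C/[C@@](C(=O)OC)(C)COC(C)(C)C | intermediate (not isolated)
13 | methyl (2S,3S,4E)-2-(tert-butoxymethyl)-2-methyl-3-[(methylsulfanyl)carbonylsulfanyl]hex-4-enoate | C/C=C/[C@H](SC(=O)SC)[C@@](C(=O)OC)(C)COC(C)(C)C | intermediate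
14 | 3,3-dimethoxybutan-2-one | CC(=O)C(C)(OC)OC | starting material
15 | dimethyl (2-oxopropyl)phosphonate | CC(=O)CP(=O)(OC)OC | starting material
16 | (3E)-5,5-dimethoxy-4-methylhex-3-en-2-one | CC(=O)/C=C(\C)C(C)(OC)OC | intermediate
17 | (3Z)-4-(bromomethyl)-5,5-dimethoxyhex-3-en-2-one | CC(=O)/C=C(\CBr)C(C)(OC)OC | intermediate
18 | methyl (2S,3S,4E)-2-(tert-butoxymethyl)-2-methyl-3-sulfanylhex-4-enoate | C/C=C/[C@H](S)[C@@](C(=O)OC)(C)COC(C)(C)C | intermediate (not isolated)
19 | methyl (2S,3S,4E)-2-(tert-butoxymethyl)-3-{[(2Z)-2-(1,1-dimethoxyethyl)-4-oxopent-2-en-1-yl]sulfanyl}-2-methylhex-4-enoate | CC(=O)/C=C(\CS[C@@H](/C=C/C)[C@@](C(=O)OC)(C)COC(C)(C)C)C(C)(OC)OC | intermediate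
20 | trifluoroacetyl diketone of 19 (6,6,6-trifluoro-3,5-dioxo chain in place of the acetyl group) | O=C(CC(=O)/C=C(\CS[C@@H](/C=C/C)[C@@](C(=O)OC)(C)COC(C)(C)C)C(C)(OC)OC)C(F)(F)F | intermediate (not isolated)
21 | methyl (2S,3S,4E)-2-(tert-butoxymethyl)-3-{[(2Z)-5-diazo-2-(1,1-dimethoxyethyl)-4-oxopent-2-en-1-yl]sulfanyl}-2-methylhex-4-enoate | [N-]=[N+]=CC(=O)/C=C(\CS[C@@H](/C=C/C)[C@@](C(=O)OC)(C)COC(C)(C)C)C(C)(OC)OC | intermediate
22 | cyclic sulfonium ylide (3-oxo-3,6-dihydro-2H-thiopyran-1-ium-2-ide carrying the S-allyl group, sulfur configuration not defined) | O=C1[CH-][S+]([C@@H](/C=C/C)[C@@](C(=O)OC)(C)COC(C)(C)C)CC(C(C)(OC)OC)=C1 | intermediate (not isolated)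
23 | methyl (2S,3E,5S)-2-(tert-butoxymethyl)-5-[(2R)-5-(1,1-dimethoxyethyl)-3-oxo-3,6-dihydro-2H-thiopyran-2-yl]-2-methylhex-3-enoate | O=C1C=C(C(C)(OC)OC)CS[C@@H]1[C@@H](C)/C=C/[C@@](C(=O)OC)(C)COC(C)(C)C | intermediate
24 | thia-bridged cage adduct (bicyclo[3.1.1]heptan-2-one, C3–S–CH2–C6 bridge, 6-(1,1-dimethoxyethyl), 4-methyl, C7 side chain anti) | COC(C)(OC)[C@]2(CS4)[C@@H]3[C@@H]([C@H]2C(=O)[C@H]4[C@H]3C)[C@@](C)(COC(C)(C)C)C(=O)OC | intermediate
25 | desulfurised dimethyl ketal (6-(1,1-dimethoxyethyl)-4,6-dimethyl-2-oxobicyclo[3.1.1]heptan-7-yl ester) | COC(C)(OC)[C@]2(C)[C@@H]3[C@@H]([C@H]2C(=O)C[C@H]3C)[C@@](C)(COC(C)(C)C)C(=O)OC | intermediate (not isolated)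
26 | methyl (2S)-2-[6-acetyl-4,6-dimethyl-2-oxobicyclo[3.1.1]heptan-7-yl]-3-tert-butoxy-2-methylpropanoate (acetyl and C7 side chain anti to the C2–C4 bridge, 4-methyl on the C7 side) | CC(=O)[C@]2(C)[C@@H]3[C@@H]([C@H]2C(=O)C[C@H]3C)[C@@](C)(COC(C)(C)C)C(=O)OC | intermediate
27 | 15-tert-butoxylongipinane-1,7,9-trione | O=C1CC(=O)[C@]2(C)[C@@H]3[C@@H]([C@H]2C(=O)C[C@H]3C)[C@@]1(C)COC(C)(C)C | intermediate
28 | 15-hydroxylongipinane-1,7,9-trione | O=C1CC(=O)[C@]2(C)[C@@H]3[C@@H]([C@H]2C(=O)C[C@H]3C)[C@@]1(C)CO | intermediate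
29 | (7R)-7,15-dihydroxylongipinane-1,9-dione | O[C@@H]1CC(=O)[C@]2(C)[C@@H]3[C@@H]([C@H]2C(=O)C[C@H]3C)[C@@]1(C)CO | intermediate (not isolated)
30 | (7R,9R)-7,9,15-trihydroxylongipinan-1-one | O[C@@H]1C[C@@H](O)[C@]2(C)[C@@H]3[C@@H]([C@H]2C(=O)C[C@H]3C)[C@@]1(C)CO | intermediate
31 | 15-(tert-butyldimethylsilyloxy)-7,9-dihydroxylongipinan-1-one | O[C@@H]1C[C@@H](O)[C@]2(C)[C@@H]3[C@@H]([C@H]2C(=O)C[C@H]3C)[C@@]1(C)CO[Si](C)(C)C(C)(C)C | intermediate
32 | (2Z)-2-methylbut-2-enoic acid (angelic acid) | C/C=C(/C)C(=O)O | starting material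
33 | 15-(tert-butyldimethylsilyloxy)-7,9-bis{[(2Z)-2-methylbut-2-enoyl]oxy}longipinan-1-one | C/C=C(/C)C(=O)O[C@@H]1C[C@@H](OC(=O)/C(C)=C\C)[C@]2(C)[C@@H]3[C@@H]([C@H]2C(=O)C[C@H]3C)[C@@]1(C)CO[Si](C)(C)C(C)(C)C | intermediate
34 | (3R,4S,5S,6S,7R,9R,10R,11R)-15-hydroxy-7,9-bis{[(2Z)-2-methylbut-2-enoyl]oxy}longipinan-1-one | C/C=C(/C)C(=O)O[C@@H]1C[C@@H](OC(=O)/C(C)=C\C)[C@]2(C)[C@@H]3[C@@H]([C@H]2C(=O)C[C@H]3C)[C@@]1(C)CO | target

**Step count and risks**

Total step count: 21. Longest linear sequence: 19 (steps 1–8 and 11–21; steps 9 and 10 form the side branch).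

Steps most likely to fail:

- Step 14. The sulfur lone pair may quench the enone triplet by charge transfer, or the C–S bonds alpha and gamma to the chromophore may cleave photochemically, so that cycloaddition is inefficient. The fallback sets out from 23 and returns at 26. Sulfur is oxidised chemoselectively with NaIO4 (MeOH/H2O, 0 °C) to the thiopyranone S-oxide F1, which no longer has the donor lone pair. F1 is irradiated at −20 °C under triplet sensitisation (thioxanthen-9-one, 405 nm) to the S-oxide cage adduct F2. Raney nickel (Ni), which also removes sulfoxide sulfur, followed by 1 M HCl then gives 26.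
- Step 13. The carbenoid may be diverted (dimerisation, cyclopropanation of the side-chain alkene, C–H insertion) before sulfur captures it. The fallback sets out from 21 and returns at 23 by classical salt chemistry. Dry HCl (1 equiv, Et2O, −30 °C) converts the diazoketone into the chloromethyl ketone F3. NaI in acetone induces intramolecular S-alkylation to the thianium iodide F4. K2CO3 in CH2Cl2 then deprotonates between sulfonium and carbonyl to give ylide 22, which rearranges to 23.
- Step 16. Enolate attack on the neopentyl-type methyl ester may be too slow, so that retro-Claisen cleavage or intermolecular condensation wins. The fallback sets out from 26 and returns at 27. The hindered methyl ester is cleaved by SN2 demethylation (LiI, pyridine, 110 °C) to the carboxylic acid F5, which is activated with 1,1'-carbonyldiimidazole as the acyl imidazole F6. LiN(SiMe3)2 (2.2 equiv, THF, −78 → 0 °C) then effects intramolecular C-acylation of the methyl ketone enolate to give 27.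

Further compounds
F1 | step 14 | S-oxide of 23 (sulfur configuration not defined) | O=C1C=C(C(C)(OC)OC)CS(=O)[C@@H]1[C@@H](C)/C=C/[C@@](C(=O)OC)(C)COC(C)(C)C
F2 | step 14 | S-oxide of cage adduct 24 | COC(C)(OC)[C@]2(CS4(=O))[C@@H]3[C@@H]([C@H]2C(=O)[C@H]4[C@H]3C)[C@@](C)(COC(C)(C)C)C(=O)OC
F3 | step 13 | methyl (2S,3S,4E)-2-(tert-butoxymethyl)-3-{[(2Z)-5-chloro-2-(1,1-dimethoxyethyl)-4-oxopent-2-en-1-yl]sulfanyl}-2-methylhex-4-enoate | ClCC(=O)/C=C(\CS[C@@H](/C=C/C)[C@@](C(=O)OC)(C)COC(C)(C)C)C(C)(OC)OC
F4 | step 13 | 1-allyl-5-(1,1-dimethoxyethyl)-3-oxo-3,6-dihydro-2H-thiopyran-1-ium iodide (allyl = the hexenoate C3 unit of 19) | O=C1C[S+]([C@@H](/C=C/C)[C@@](C(=O)OC)(C)COC(C)(C)C)CC(C(C)(OC)OC)=C1.[I-]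
F5 | step 16 | (2S)-2-[6-acetyl-4,6-dimethyl-2-oxobicyclo[3.1.1]heptan-7-yl]-3-tert-butoxy-2-methylpropanoic acid | CC(=O)[C@]2(C)[C@@H]3[C@@H]([C@H]2C(=O)C[C@H]3C)[C@@](C)(COC(C)(C)C)C(=O)O
F6 | step 16 | N-acyl imidazole of F5 | CC(=O)[C@]2(C)[C@@H]3[C@@H]([C@H]2C(=O)C[C@H]3C)[C@@](C)(COC(C)(C)C)C(=O)n1ccnc1
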